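## Retrosynthetic overview

1. Target 28 ⇒ one acidic unmasking of 27 ⇒ Stille disconnection at C2–C1' into 2‑bromoenone 19 and (R,E)‑vinylstannane 26, which comes from (R)‑propylene oxide.
2. 19 ⇒ enone 15 by β‑(tert‑butoxymethyl)ation with re‑oxidation (C3), then α‑bromination (C2).
3. 15 ⇒ allylic γ‑lactone 12 (lactol Wittig builds the butenoate, C1–OH is oxidised). 12 ⇒ amide 9 by iodolactonisation and elimination, which puts O on C1 and moves the alkene to C2=C3.
4. Key step: the C6–CH2 bond forms in a suprafacial Eschenmoser–Claisen [3,3] shift of allylic alcohol 7. It carries the C–O configuration over to C6, cis to the diol.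
5. 7 ⇒ enone 6 ⇒ (−)‑quinic acid. The carbocycle is bought intact, and only temporary rings are made, in this order: lactone and dioxolane (step 1), then γ‑lactone (step 7).

Convention and assumption: ring atoms carry the target numbering throughout (C1 = C=O, C2 = alkenyl carbon, C3 = CH2OH carbon, C4/C5 = carbinols, C6 = butenoate‑bearing carbon). All reagents named under "Conditions" are taken as purchasable.

## Route

Step 1
Reactants: 1 (−)‑quinic acid
Product: 2 3,4‑O‑isopropylidene‑1,5‑quinide (lactone between the carboxyl group and the trans OH, dioxolane on the cis diol)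
Conditions: Me2C(OMe)2, TsOH (cat.), acetone, reflux
Reagents that add atoms: 2,2‑dimethoxypropane, COC(C)(C)OC
Why: Acid‑catalysed transacetalisation with lactonisation; only the cis 3,4‑diol can form the dioxolane and only the 5‑OH syn to CO2H can lactonise, so no stereocentre changes.

Step 2
Reactants: 2 3,4‑O‑isopropylidene‑1,5‑quinide
Product: 3 triol: 1‑(hydroxymethyl)‑3,4‑O‑isopropylidene‑cyclohexane‑1,3,4,5‑tetrol
Conditions: NaBH4, EtOH, 0 °C → rt
Reagents that add atoms: none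
Why: Borohydride reduction of the strained lactone exposes the 1,2‑diol needed for cleavage and leaves all stereocentres alone.

Step 3
Reactants: 3 triol
Product: 4 (3R,4S,5R)‑5‑hydroxy‑3,4‑(isopropylidenedioxy)cyclohexan‑1‑one
Conditions: NaIO4, H2O, 0 °C → rt
Reagents that add atoms: none
Why: Malaprade glycol cleavage removes the exocyclic CH2OH carbon and gives the ring ketone (future C2).

Step 4
Reactants: 4 β‑hydroxy ketone
Product: 6 (4S,5R)‑4,5‑(isopropylidenedioxy)cyclohex‑2‑en‑1‑one, via mesylate 5 (not isolated)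
Conditions: MsCl, Et3N, CH2Cl2, 0 °C → rt
Reagents that add atoms: methanesulfonyl chloride, CS(=O)(=O)Cl (its atoms stay only in 5)
Why: Mesylation is followed by E1cB elimination of the β‑mesyloxy ketone, and the two dioxolane centres (future C4, C5) are retained.

Step 5
Reactants: 6 enone
Product: 7 (1S,4S,5R)‑4,5‑(isopropylidenedioxy)cyclohex‑2‑en‑1‑ol (OH cis to the dioxolane)
Conditions: NaBH4, CeCl3·7H2O, MeOH, 0 °C
Reagents that add atoms: none
Why: Luche 1,2‑reduction; axial hydride attack comes from the face opposite the dioxolane, so the new carbinol OH lies on the dioxolane face under control of the quinic acid centres.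

Step 6
Reactants: 7 allylic alcohol
Product: 9 2‑[(1S,5R,6S)‑5,6‑(isopropylidenedioxy)cyclohex‑2‑en‑1‑yl]‑N,N‑dimethylacetamide (all‑cis), via ketene N,O‑acetal 8 (not isolated)
Conditions: MeC(OMe)2NMe2, xylene, 140 °C (MeOH distilled off)
Reagents that add atoms: N,N‑dimethylacetamide dimethyl acetal, COC(C)(OC)N(C)C
Why: Eschenmoser–Claisen [3,3]‑sigmatropic rearrangement; the suprafacial shift delivers CH2CONMe2 to the face that carried the C–O bond, which sets C6 cis to the C5/C4 oxygens.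

Step 7
Reactants: 9 amide
Product: 11 iodolactone (cis‑fused γ‑lactone C6–CH2–C(=O)–O–C1, iodine on C2 trans to the C1–O bond), via iodo iminium ether 10 (not isolated)
Conditions: I2, THF/H2O (1:1), rt, dark
Reagents that add atoms: iodine, II; water, O
Why: Iodolactonisation of a γ,δ‑unsaturated amide; the tether can only reach C1 from its own face (anti to the iodonium ion), so oxygen goes to C1 with full regiocontrol.

Step 8
Reactants: 11 iodolactone
Product: 12 allylic γ‑lactone (C2=C3 alkene, C1–O lactone cis‑fused at C1/C6)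
Conditions: DBU, toluene, 90 °C
Reagents that add atoms: none
Why: Anti E2 dehydroiodination; only a C3–H can be antiperiplanar to C2–I because C1–H is syn to it, so the alkene ends up at C2=C3.

Step 9
Reactants: 12 allylic lactone
Product: 14 tert‑butyl (E)‑4‑[(C1‑hydroxy, 4,5‑isopropylidenedioxy)cyclohex‑2‑en‑6‑yl]‑2‑methylbut‑2‑enoate (all four ring substituents cis), via lactol 13 (not isolated)
Conditions: DIBAL‑H (1.1 equiv), CH2Cl2, −78 °C, Rochelle work‑up; crude 13, Ph3P=C(Me)CO2t‑Bu, toluene, 80 °C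
Reagents that add atoms: tert‑butyl 2‑(triphenyl‑λ5‑phosphanylidene)propanoate, CC(C(=O)OC(C)(C)C)=P(c1ccccc1)(c1ccccc1)c1ccccc1
Why: Half‑reduction of the lactone, then Wittig olefination of the open hydroxy‑aldehyde form; the stabilised α‑methyl ylide gives the E‑trisubstituted enoate and frees C1–OH.

Step 10
Reactants: 14 hydroxy enoate
Product: 15 (4R,5S,6R)‑enone: tert‑butyl (E)‑4‑[4,5‑(isopropylidenedioxy)‑1‑oxocyclohex‑2‑en‑6‑yl]‑2‑methylbut‑2‑enoate
Conditions: Dess–Martin periodinane, CH2Cl2, rt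
Reagents that add atoms: none
Why: Neutral Dess–Martin oxidation of the allylic alcohol gives the C1 ketone without base, so C6 is not epimerised and the β‑alkoxy group is not eliminated.

Step 11
Reactants: 15 enone
Product: 17 3‑(tert‑butoxymethyl) enone, (4R,5S,6R), via silyl enol ether 16 (not isolated)
Conditions: t‑BuOCH2Li (t‑BuOMe, s‑BuLi, t‑BuOK, −78 °C; LiBr), CuBr·SMe2, TMSCl, THF, −78 °C; crude 16, Pd(OAc)2, MeCN, rt
Reagents that add atoms: tert‑butyl methyl ether, COC(C)(C)C (delivered as the t‑BuOCH2 cuprate); chlorotrimethylsilane, C[Si](C)(C)Cl (atoms only in 16)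
Why: Gilman conjugate addition anti to the dioxolane is trapped as the regiodefined enol silane, and Saegusa–Ito oxidation restores C2=C3, which erases the transient C3 centre.

Step 12
Reactants: 17 3‑substituted enone
Product: 19 2‑bromo‑3‑(tert‑butoxymethyl) enone, (4R,5S,6R), via dibromide 18 (not isolated)
Conditions: Br2 (1.0 equiv), CH2Cl2, −78 → 0 °C; then Et3N, 0 °C
Reagents that add atoms: bromine, BrBr
Why: Bromination–dehydrobromination; the β,β‑dialkyl enone alkene is expected to take up Br2 faster than the tiglate‑type ester alkene, and Et3N removes the acidic C2–H (E1cB) to give the α‑bromoenone.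

Step 13
Reactants: 20 (R)‑propylene oxide; 21 (4‑bromobut‑1‑yn‑1‑yl)trimethylsilane
Product: 23 (R)‑7‑(trimethylsilyl)hept‑6‑yn‑2‑ol, via Grignard reagent 22 (not isolated)
Conditions: 21, Mg, THF; CuI (10 mol %), 20, −30 → 0 °C
Reagents that add atoms: magnesium, [Mg] (only in 22)
Why: Copper‑catalysed SN2 epoxide opening at the unsubstituted carbon keeps the bought (R) centre untouched.

Step 14
Reactants: 23 silyl alkynol
Product: 24 (R)‑hept‑6‑yn‑2‑ol
Conditions: K2CO3 (cat.), MeOH, rt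
Reagents that add atoms: none
Why: Methanolytic protodesilylation of the alkynylsilane.

Step 15
Reactants: 24 alkynol
Product: 25 (R)‑hept‑6‑yn‑2‑yl acetate
Conditions: Ac2O, pyridine, DMAP (cat.), rt
Reagents that add atoms: acetic anhydride, CC(=O)OC(C)=O
Why: O‑acylation with retention installs the natural acetate before any step that could confuse it with other hydroxyl groups.

Step 16
Reactants: 25 alkynyl acetate
Product: 26 (R,E)‑7‑(tributylstannyl)hept‑6‑en‑2‑yl acetate
Conditions: Bu3SnH, Pd2(dba)3 (cat.), Cy3P·HBF4 (cat.), i‑Pr2NEt (cat.), CH2Cl2, 0 °C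
Reagents that add atoms: tributyltin hydride, CCCC[SnH](CCCC)CCCC
Why: Pd‑catalysed syn hydrostannation with a bulky phosphine places tin on the terminal carbon, gives the E‑vinylstannane and tolerates the ester.

Step 17
Reactants: 19 2‑bromoenone; 26 vinylstannane
Product: 27 fully protected pestallic acid J (tert‑butyl ester, tert‑butyl ether, 4,5‑acetonide, side‑chain acetate)
Conditions: Pd2(dba)3·CHCl3 (5 mol %), AsPh3 (20 mol %), CuI (10 mol %), NMP, 60 °C
Reagents that add atoms: none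
Why: Stille coupling under neutral conditions retains the E geometry and spares the base‑sensitive β‑alkoxy ketone, C6–H and the acetate.

Step 18
Reactants: 27 protected compound
Product: 28 pestallic acid J
Conditions: TFA/CH2Cl2/H2O (5:5:1), 0 °C → rt
Reagents that add atoms: none
Why: One acidolysis removes the tert‑butyl ester, the tert‑butyl ether (E1 loss of isobutene) and the acetonide (hydrolysis), while the secondary acetate and all four stereocentres are unaffected.

## Compound list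

| No. | Name | SMILES | Role |
|---|---|---|---|
| 1 | (−)‑quinic acid | OC(=O)[C@]1(O)C[C@@H](O)[C@@H](O)[C@H](O)C1 | starting material |
| 2 | 3,4‑O‑isopropylidene‑1,5‑quinide | O[C@@]12C[C@H]3OC(C)(C)O[C@H]3[C@@H](C1)OC2=O | intermediate |
| 3 | triol (reduced quinide acetonide) | OC[C@]1(O)C[C@H]2OC(C)(C)O[C@H]2[C@H](O)C1 | intermediate |
| 4 | (3R,4S,5R)‑5‑hydroxy‑3,4‑(isopropylidenedioxy)cyclohexanone | O=C1C[C@H]2OC(C)(C)O[C@H]2[C@H](O)C1 | intermediate |
| 5 | mesylate of 4 | O=C1C[C@H]2OC(C)(C)O[C@H]2[C@H](OS(C)(=O)=O)C1 | intermediate |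
| 6 | (4S,5R)‑4,5‑(isopropylidenedioxy)cyclohex‑2‑enone | O=C1C[C@H]2OC(C)(C)O[C@H]2C=C1 | intermediate |
| 7 | (1S,4S,5R)‑allylic alcohol, OH cis to dioxolane | O[C@H]1C[C@H]2OC(C)(C)O[C@H]2C=C1 | intermediate |
| 8 | ketene N,O‑acetal of 7 | C=C(N(C)C)O[C@H]1C[C@H]2OC(C)(C)O[C@H]2C=C1 | intermediate |
| 9 | all‑cis cyclohexenyl‑N,N‑dimethylacetamide | CN(C)C(=O)C[C@H]1C=CC[C@H]2OC(C)(C)O[C@@H]12 | intermediate |
| 10 | iodo iminium ether iodide | C[N+](C)=C1C[C@H]2[C@@H](O1)[C@H](I)C[C@H]3OC(C)(C)O[C@@H]23.[I-] | intermediate |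
| 11 | iodolactone | O=C1C[C@H]2[C@@H](O1)[C@H](I)C[C@H]3OC(C)(C)O[C@@H]23 | intermediate |
| 12 | allylic γ‑lactone | O=C1C[C@H]2[C@@H](O1)C=C[C@H]3OC(C)(C)O[C@@H]23 | intermediate |
| 13 | lactol (anomer mixture) | OC1C[C@H]2[C@@H](O1)C=C[C@H]3OC(C)(C)O[C@@H]23 | intermediate |
| 14 | C1‑hydroxy E‑enoate | CC(C)(C)OC(=O)/C(C)=C/C[C@H]1[C@@H](O)C=C[C@H]2OC(C)(C)O[C@@H]12 | intermediate |
| 15 | (4R,5S,6R)‑enone | CC(C)(C)OC(=O)/C(C)=C/C[C@H]1C(=O)C=C[C@H]2OC(C)(C)O[C@@H]12 | intermediate |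
| 16 | TMS enol ether, C3‑CH2Ot‑Bu trans to dioxolane | CC(C)(C)OC(=O)/C(C)=C/C[C@H]1C(O[Si](C)(C)C)=C[C@H](COC(C)(C)C)[C@H]2OC(C)(C)O[C@@H]12 | intermediate |
| 17 | 3‑(tert‑butoxymethyl) enone | CC(C)(C)OC(=O)/C(C)=C/C[C@H]1C(=O)C=C(COC(C)(C)C)[C@H]2OC(C)(C)O[C@@H]12 | intermediate |
| 18 | 2,3‑dibromide (anti adduct) | CC(C)(C)OC(=O)/C(C)=C/C[C@H]1C(=O)[C@H](Br)[C@](Br)(COC(C)(C)C)[C@H]2OC(C)(C)O[C@@H]12 | intermediate |
| 19 | 2‑bromo‑3‑(tert‑butoxymethyl) enone | CC(C)(C)OC(=O)/C(C)=C/C[C@H]1C(=O)C(Br)=C(COC(C)(C)C)[C@H]2OC(C)(C)O[C@@H]12 | intermediate |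
| 20 | (R)‑propylene oxide | C[C@@H]1CO1 | starting material |
| 21 | (4‑bromobut‑1‑yn‑1‑yl)trimethylsilane | C[Si](C)(C)C#CCCBr | starting material |
| 22 | 4‑(trimethylsilyl)but‑3‑ynylmagnesium bromide | C[Si](C)(C)C#CCC[Mg]Br | intermediate |
| 23 | (R)‑7‑(trimethylsilyl)hept‑6‑yn‑2‑ol | C[C@@H](O)CCCC#C[Si](C)(C)C | intermediate |
| 24 | (R)‑hept‑6‑yn‑2‑ol | C[C@@H](O)CCCC#C | intermediate |
| 25 | (R)‑hept‑6‑yn‑2‑yl acetate | CC(=O)O[C@H](C)CCCC#C | intermediate |
| 26 | (R,E)‑7‑(tributylstannyl)hept‑6‑en‑2‑yl acetate | CC(=O)O[C@H](C)CCC/C=C/[Sn](CCCC)(CCCC)CCCC | intermediate |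
| 27 | protected pestallic acid J | CC(C)(C)OC(=O)/C(C)=C/C[C@H]1C(=O)C(/C=C/CCC[C@@H](C)OC(C)=O)=C(COC(C)(C)C)[C@H]2OC(C)(C)O[C@@H]12 | intermediate |
| 28 | pestallic acid J | CC(=O)O[C@H](C)CCC/C=C/C1=C(CO)[C@@H](O)[C@@H](O)[C@@H](C/C=C(\C)C(=O)O)C1=O | target |

## Step count and risks

Total step count: 18. Longest linear sequence: 14 (steps 1–12, 17, 18).

**Step 11.** The α‑alkoxymethyl cuprate may be too unreactive or unstable. The fallback sets out from 15 and comes back at 17.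
- Add the robust divinylcuprate with TMSCl to give the 3‑vinyl silyl enol ether F1.
- Oxidise with Pd(OAc)2 to the 3‑vinyl enone F2.
- Cleave only the terminal, electron‑rich vinyl group (cat. OsO4, NaIO4, 2,6‑lutidine) to the 3‑formyl enone F3.
- Reduce the aldehyde chemoselectively with NaBH(OAc)3 to the 3‑(hydroxymethyl) enone F4.
- tert‑Butylate with t‑BuOC(=NH)CCl3 and cat. BF3·OEt2 to reach 17.

**Step 12.** The α‑halogenation of a β‑substituted enone carries a chemoselectivity risk. The fallback sets out from 15 and comes back at 27.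
- Halogenate while C3 is still unsubstituted (I2, pyridine) to the 2‑iodoenone F5.
- Couple F5 with 26 (Stille, rt) to the 2‑alkenyl enone F6.
- Only then add the tert‑butoxymethyl cuprate with TMSCl to give the silyl dienol ether F7.
- Re‑oxidise with Pd(OAc)2 to 27, so that 17–19 are bypassed.

**Step 18.** The β‑hydroxy ketone may dehydrate or aromatise in TFA. The fallback sets out from 27 and comes back at 28.
- Unmask in two mild stages. First 80 % aq. AcOH at 40 °C removes only the acetonide and gives the diol di‑tert‑butyl compound F8.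
- Then 85 % aq. H3PO4 in toluene at rt cleaves the tert‑butyl ester and ether.

Further compounds
F1 | step 11 | 3‑vinyl silyl enol ether | CC(C)(C)OC(=O)/C(C)=C/C[C@H]1C(O[Si](C)(C)C)=C[C@H](C=C)[C@H]2OC(C)(C)O[C@@H]12
F2 | step 11 | 3‑vinyl enone | CC(C)(C)OC(=O)/C(C)=C/C[C@H]1C(=O)C=C(C=C)[C@H]2OC(C)(C)O[C@@H]12
F3 | step 11 | 3‑formyl enone | CC(C)(C)OC(=O)/C(C)=C/C[C@H]1C(=O)C=C(C=O)[C@H]2OC(C)(C)O[C@@H]12
F4 | step 11 | 3‑(hydroxymethyl) enone | CC(C)(C)OC(=O)/C(C)=C/C[C@H]1C(=O)C=C(CO)[C@H]2OC(C)(C)O[C@@H]12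
F5 | step 12 | 2‑iodoenone | CC(C)(C)OC(=O)/C(C)=C/C[C@H]1C(=O)C(I)=C[C@H]2OC(C)(C)O[C@@H]12
F6 | step 12 | 2‑alkenyl enone | CC(C)(C)OC(=O)/C(C)=C/C[C@H]1C(=O)C(/C=C/CCC[C@@H](C)OC(C)=O)=C[C@H]2OC(C)(C)O[C@@H]12
F7 | step 12 | silyl dienol ether | CC(C)(C)OC(=O)/C(C)=C/C[C@H]1C(O[Si](C)(C)C)=C(/C=C/CCC[C@@H](C)OC(C)=O)[C@H](COC(C)(C)C)[C@H]2OC(C)(C)O[C@@H]12
F8 | step 18 | diol di‑tert‑butyl compound | CC(=O)O[C@H](C)CCC/C=C/C1=C(COC(C)(C)C)[C@@H](O)[C@@H](O)[C@@H](C/C=C(\C)C(=O)OC(C)(C)C)C1=O
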